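**Strategy.** The oxepine ring (O1, C2 to C7) is opened at C2–C3 and at C5=C6, so that C3–C4–C5 becomes acrolein. One flask operation joins three components. The captodative radical of a tert-butyl dioxolanone made from (R)-malic acid adds to acrolein (C2–C3; the acetal tert-butyl group fixes the C2 quaternary centre). Silanolate then unveils the tertiary alkoxide, and a Schweizer oxa-Michael/Wittig annulation with a side-chain vinylphosphonium salt closes O1–C7 and C5=C6. The step exploits C2 as the α-carbon of an α-hydroxy acid and C5=C6–C7–O1 as an allyl ether. The precursors are a bromodioxolanone, acrolein and the vinylphosphonium triflate; later steps add the aryl ketone and the coumarate.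

Key step: step 8

Remark (assumption): (R)-malic acid, 6-methylhept-5-en-2-one, acrolein, 2-bromohydroquinone and p-coumaric acid are taken as the commercial starting materials; reagents such as pivalaldehyde, TBSCl and PPh3 are not numbered.

Step 1
Reactants: 1 (R)-malic acid
Product: 2 (2R,4R)-2-tert-butyl-5-oxo-1,3-dioxolane-4-acetic acid
Conditions: t-BuCHO, p-TsOH (cat.), H2SO4 (cat.), pentane, reflux, Dean–Stark; recrystallisation
Reagents that add atoms: pivalaldehyde, CC(C)(C)C=O
Why: Acid-catalysed acetalisation of the α-hydroxy acid with azeotropic removal of water (dioxolanone formation) should give the five-membered acylal in which the existing (R) centre places the new acetal centre with tert-butyl cis to the CH2CO2H arm, the isomer that crystallises.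

Step 2
Reactants: 2 (2R,4R)-2-tert-butyl-5-oxo-1,3-dioxolane-4-acetic acid
Product: 4 2-[(2R,4R)-2-tert-butyl-5-oxo-1,3-dioxolan-4-yl]-N-methoxy-N-methylacetamide, via acyl imidazole 3 (not isolated)
Conditions: CDI, CH2Cl2, 0 °C to rt; then MeNH(OMe)·HCl, rt
Reagents that add atoms: N,O-dimethylhydroxylamine hydrochloride, CNOC.Cl
Why: Carbonyldiimidazole activates only the free side-chain acid and the acyl imidazole is trapped by N,O-dimethylhydroxylamine (Weinreb amide formation) without touching either stereocentre.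

Step 3
Reactants: 4 2-[(2R,4R)-2-tert-butyl-5-oxo-1,3-dioxolan-4-yl]-N-methoxy-N-methylacetamide
Product: 5 2-[(2S,4S)-4-bromo-2-tert-butyl-5-oxo-1,3-dioxolan-4-yl]-N-methoxy-N-methylacetamide
Conditions: NBS, AIBN (cat.), CCl4, reflux; filtered and used crude
Reagents that add atoms: N-bromosuccinimide, O=C1CCC(=O)N1Br
Why: Radical bromination (Wohl–Ziegler type) should occur at the captodative ring C–H between the ring oxygen and the lactone carbonyl, which is the known behaviour of 2-tert-butyl-1,3-dioxolan-4-ones, and the configuration of this carbon is irrelevant because it becomes a planar radical in step 8.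

Step 4
Reactants: 6 6-methylhept-5-en-2-one
Product: 7 (E)-7-hydroxy-6-methylhept-5-en-2-one
Conditions: SeO2 (cat.), t-BuOOH, salicylic acid (cat.), CH2Cl2, 0 °C to rt
Reagents that add atoms: tert-butyl hydroperoxide, CC(C)(C)OO
Why: Catalytic SeO2 with t-BuOOH (allylic oxidation by ene reaction and [2,3]-sigmatropic shift) oxidises the methyl group trans to the chain of the trisubstituted alkene and thereby sets the E-allylic alcohol.

Step 5
Reactants: 7 (E)-7-hydroxy-6-methylhept-5-en-2-one
Product: 8 (E)-7-(tert-butyldimethylsilyloxy)-6-methylhept-5-en-2-one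
Conditions: TBSCl, imidazole, DMF, rt
Reagents that add atoms: tert-butyldimethylsilyl chloride, CC(C)(C)[Si](C)(C)Cl
Why: Standard silylation protects the primary allylic alcohol as a TBS ether that survives the strong bases used later.

Step 6
Reactants: 8 (E)-7-(tert-butyldimethylsilyloxy)-6-methylhept-5-en-2-one
Product: 10 (E)-7-(tert-butyldimethylsilyloxy)-6-methylhepta-1,5-dien-2-yl trifluoromethanesulfonate, via potassium enolate 9 (not isolated)
Conditions: KHMDS, THF, −78 °C; then PhNTf2, −78 °C to 0 °C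
Reagents that add atoms: N-phenylbis(trifluoromethanesulfonimide), O=S(=O)(N(c1ccccc1)S(=O)(=O)C(F)(F)F)C(F)(F)F
Why: Kinetic deprotonation of the methyl ketone at the CH3 group followed by O-sulfonylation with PhNTf2 (enol triflate formation) should give the 1,1-disubstituted vinyl triflate.

Step 7
Reactants: 10 (E)-7-(tert-butyldimethylsilyloxy)-6-methylhepta-1,5-dien-2-yl trifluoromethanesulfonate
Product: 11 [(E)-7-(tert-butyldimethylsilyloxy)-6-methylhepta-1,5-dien-2-yl]triphenylphosphonium trifluoromethanesulfonate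
Conditions: PPh3, Pd(PPh3)4 (cat.), THF, reflux
Reagents that add atoms: triphenylphosphine, c1ccc(P(c2ccccc2)c2ccccc2)cc1
Why: Palladium(0)-catalysed C–P coupling of a vinyl triflate with triphenylphosphine (oxidative addition, then reductive elimination of the phosphonium ion) is a known route to 1-substituted vinylphosphonium triflates.

Step 8
Reactants: 5 2-[(2S,4S)-4-bromo-2-tert-butyl-5-oxo-1,3-dioxolan-4-yl]-N-methoxy-N-methylacetamide, 12 acrolein, 11 [(E)-7-(tert-butyldimethylsilyloxy)-6-methylhepta-1,5-dien-2-yl]triphenylphosphonium trifluoromethanesulfonate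
Product: 15 (2R)-6-[(3E)-5-(tert-butyldimethylsilyloxy)-4-methylpent-3-en-1-yl]-2-[2-(methoxy(methyl)amino)-2-oxoethyl]-2,3,4,7-tetrahydrooxepine-2-carboxylic acid, via aldehyde dioxolanone 13 (not isolated), via dipotassium alkoxide carboxylate 14 (not isolated)
Conditions: (i) 12, Bu3SnH (slow addition), Et3B/air, toluene, −20 °C, then MeCN/hexane partition and evaporation; (ii) KOSiMe3 (2.1 equiv), THF, −20 to 0 °C, then evaporation of t-BuCHO; (iii) 11, THF/DMF, 0 to 40 °C; aq. HCl work-up
Reagents that add atoms: potassium trimethylsilanolate, C[Si](C)(C)[O-].[K+]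
Why: Proposed new method: Et3B/air and Bu3SnH convert bromide 5 into a captodative dioxolan-4-on-5-yl radical that adds to the CH2 end of acrolein (Giese reaction) to give aldehyde 13, silanolate then opens the acylal lactone with loss of pivalaldehyde to give 14 (the open form of a γ-lactol alkoxide with an inert carboxylate), and its alkoxide adds to the CH2 end of vinylphosphonium salt 11 to give a β-alkoxy ylide that olefinates the tethered aldehyde (oxa-Michael then intramolecular Wittig reaction). The closest known reaction types are Giese additions of α-bromo lactone radicals, alkoxide cleavage of 2-tert-butyl-1,3-dioxolan-4-ones and the Schweizer reaction of hydroxy carbonyl compounds with vinylphosphonium salts to 2,5-dihydrofurans and 2H-chromenes, and what is new is the seven-membered ring and the telescoping of the three events. The oxepine ring closes in the Wittig event, a seven-membered cyclisation through an oxaphosphetane between the ylide carbon C6 and the aldehyde carbon C5 that follows the intermolecular O1–C7 bond formation, and the ring enforces the cis geometry of the trisubstituted C5=C6 alkene. The only new stereocentre, C2, is set in the radical event, in which acrolein attacks the planar radical on the face opposite to the acetal tert-butyl group so that the three-carbon arm takes the place of the former hydrogen (self-regeneration of the (R)-malic acid centre, 2R). The step needs anti addition to the radical (tert-butyl shielding at low temperature), attack of silanolate on the ring carbonyl and not on the Weinreb amide (the acylal lactone is far more electrophilic), O-addition of the alkoxide and not the carboxylate to 11 (the carboxylate adduct reverts and cannot olefinate) and olefination of the tethered aldehyde and not of pivalaldehyde (removed by evaporation before 11 is added).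

Step 9
Reactants: 16 2-bromobenzene-1,4-diol
Product: 17 2-bromo-1,4-bis(tert-butyldimethylsilyloxy)benzene
Conditions: TBSCl, imidazole, DMF, rt
Reagents that add atoms: tert-butyldimethylsilyl chloride, CC(C)(C)[Si](C)(C)Cl
Why: Silylation of both phenols gives an aryl bromide that tolerates magnesium insertion.

Step 10
Reactants: 15 (2R)-6-[(3E)-5-(tert-butyldimethylsilyloxy)-4-methylpent-3-en-1-yl]-2-[2-(methoxy(methyl)amino)-2-oxoethyl]-2,3,4,7-tetrahydrooxepine-2-carboxylic acid, 17 2-bromo-1,4-bis(tert-butyldimethylsilyloxy)benzene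
Product: 19 (2R)-2-{2-[2,5-bis(tert-butyldimethylsilyloxy)phenyl]-2-oxoethyl}-6-[(3E)-5-(tert-butyldimethylsilyloxy)-4-methylpent-3-en-1-yl]-2,3,4,7-tetrahydrooxepine-2-carboxylic acid, via arylmagnesium bromide 18 (not isolated)
Conditions: 17, Mg, LiCl, THF, rt; then 15 (18 in 2.5 equiv), THF, −20 to 0 °C; aq. NH4Cl then dilute HCl
Reagents that add atoms: none
Why: The first equivalent of aryl Grignard reagent turns the acid into an inert magnesium carboxylate and the second adds to the Weinreb amide (Weinreb ketone synthesis), whose chelated tetrahedral intermediate prevents over-addition and keeps the β-alkoxy ketone masked until the acidic quench.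

Step 11
Reactants: 19 (2R)-2-{2-[2,5-bis(tert-butyldimethylsilyloxy)phenyl]-2-oxoethyl}-6-[(3E)-5-(tert-butyldimethylsilyloxy)-4-methylpent-3-en-1-yl]-2,3,4,7-tetrahydrooxepine-2-carboxylic acid
Product: 20 (2R)-2-{2-[2,5-bis(tert-butyldimethylsilyloxy)phenyl]-2-oxoethyl}-6-[(3E)-5-hydroxy-4-methylpent-3-en-1-yl]-2,3,4,7-tetrahydrooxepine-2-carboxylic acid
Conditions: AcOH/THF/H2O (3:1:1), rt
Reagents that add atoms: none
Why: Mild aqueous acid (acid-catalysed desilylation) cleaves the primary alkyl TBS ether much faster than the two aryl TBS ethers and does not enolise the β-alkoxy ketone.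

Step 12
Reactants: 21 p-coumaric acid
Product: 23 (E)-3-[4-(tert-butyldimethylsilyloxy)phenyl]prop-2-enoic acid, via bis-silyl derivative 22 (not isolated)
Conditions: TBSCl (2.3 equiv), imidazole, DMF, rt; then AcOH, THF/H2O, rt
Reagents that add atoms: tert-butyldimethylsilyl chloride, CC(C)(C)[Si](C)(C)Cl
Why: Silylation of both acidic groups followed by selective hydrolysis of the labile silyl ester leaves the phenol protected (protection of a phenol in the presence of an acid).

Step 13
Reactants: 20 (2R)-2-{2-[2,5-bis(tert-butyldimethylsilyloxy)phenyl]-2-oxoethyl}-6-[(3E)-5-hydroxy-4-methylpent-3-en-1-yl]-2,3,4,7-tetrahydrooxepine-2-carboxylic acid, 23 (E)-3-[4-(tert-butyldimethylsilyloxy)phenyl]prop-2-enoic acid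
Product: 25 (2R)-2-{2-[2,5-bis(tert-butyldimethylsilyloxy)phenyl]-2-oxoethyl}-6-[(3E)-5-{[(2E)-3-(4-(tert-butyldimethylsilyloxy)phenyl)prop-2-enoyl]oxy}-4-methylpent-3-en-1-yl]-2,3,4,7-tetrahydrooxepine-2-carboxylic acid, via acid chloride 24 (not isolated)
Conditions: 23, (COCl)2, DMF (cat.), CH2Cl2, 0 °C to rt, evaporation; then 20, pyridine, CH2Cl2, 0 °C; aq. NaHCO3 then dilute acid
Reagents that add atoms: none
Why: The acid chloride acylates the unhindered primary allylic alcohol (esterification with retention of both E alkenes), and any mixed anhydride formed at the hindered C2 carboxylic acid is hydrolysed by the bicarbonate wash.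

Step 14
Reactants: 25 (2R)-2-{2-[2,5-bis(tert-butyldimethylsilyloxy)phenyl]-2-oxoethyl}-6-[(3E)-5-{[(2E)-3-(4-(tert-butyldimethylsilyloxy)phenyl)prop-2-enoyl]oxy}-4-methylpent-3-en-1-yl]-2,3,4,7-tetrahydrooxepine-2-carboxylic acid
Product: 26 (2R)-2-[2-(2,5-dihydroxyphenyl)-2-oxoethyl]-6-[(3E)-5-{[(2E)-3-(4-hydroxyphenyl)prop-2-enoyl]oxy}-4-methylpent-3-en-1-yl]-2,3,4,7-tetrahydrooxepine-2-carboxylic acid
Conditions: TBAF, AcOH (1:1), THF, 0 °C to rt
Reagents that add atoms: none
Why: Fluoride cleaves the three aryl silyl ethers (desilylation) and the acetic acid buffer keeps phenoxide from opening the β-alkoxy ketone by retro-oxa-Michael reaction or attacking the coumarate ester, so the C2 centre is not scrambled.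

Compound list
1 | (R)-malic acid | O[C@H](CC(=O)O)C(=O)O | starting material
2 | (2R,4R)-2-tert-butyl-5-oxo-1,3-dioxolane-4-acetic acid (tert-butyl cis to the CH2CO2H arm) | OC(=O)C[C@H]1O[C@@H](C(C)(C)C)OC1=O | intermediate
3 | (2R,5R)-2-tert-butyl-5-[2-(imidazol-1-yl)-2-oxoethyl]-1,3-dioxolan-4-one | O=C(C[C@H]1O[C@@H](C(C)(C)C)OC1=O)n1ccnc1 | intermediate (not isolated)
4 | 2-[(2R,4R)-2-tert-butyl-5-oxo-1,3-dioxolan-4-yl]-N-methoxy-N-methylacetamide | CON(C)C(=O)C[C@H]1O[C@@H](C(C)(C)C)OC1=O | intermediate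
5 | 2-[(2S,4S)-4-bromo-2-tert-butyl-5-oxo-1,3-dioxolan-4-yl]-N-methoxy-N-methylacetamide (Br trans to tert-butyl) | CON(C)C(=O)C[C@@]1(Br)O[C@@H](C(C)(C)C)OC1=O | intermediate
6 | 6-methylhept-5-en-2-one | CC(=O)CCC=C(C)C | starting material
7 | (E)-7-hydroxy-6-methylhept-5-en-2-one | C/C(=C\CCC(C)=O)CO | intermediate
8 | (E)-7-(tert-butyldimethylsilyloxy)-6-methylhept-5-en-2-one | C/C(=C\CCC(C)=O)CO[Si](C)(C)C(C)(C)C | intermediate
9 | potassium (E)-7-(tert-butyldimethylsilyloxy)-6-methylhepta-1,5-dien-2-olate | C/C(=C\CCC(=C)[O-])CO[Si](C)(C)C(C)(C)C.[K+] | intermediate (not isolated)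
10 | (E)-7-(tert-butyldimethylsilyloxy)-6-methylhepta-1,5-dien-2-yl trifluoromethanesulfonate | C/C(=C\CCC(=C)OS(=O)(=O)C(F)(F)F)CO[Si](C)(C)C(C)(C)C | intermediate
11 | [(E)-7-(tert-butyldimethylsilyloxy)-6-methylhepta-1,5-dien-2-yl]triphenylphosphonium trifluoromethanesulfonate | C/C(=C\CCC(=C)[P+](c1ccccc1)(c1ccccc1)c1ccccc1)CO[Si](C)(C)C(C)(C)C.[O-]S(=O)(=O)C(F)(F)F | intermediate
12 | acrolein | C=CC=O | starting material
13 | 2-[(2R,4R)-2-tert-butyl-5-oxo-4-(3-oxopropyl)-1,3-dioxolan-4-yl]-N-methoxy-N-methylacetamide (3-oxopropyl trans to tert-butyl) | CON(C)C(=O)C[C@@]1(CCC=O)O[C@@H](C(C)(C)C)OC1=O | intermediate (not isolated)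
14 | dipotassium (2R)-2-[2-(methoxy(methyl)amino)-2-oxoethyl]-2-oxido-5-oxopentanoate (open form of the γ-lactol) | CON(C)C(=O)C[C@@](CCC=O)([O-])C(=O)[O-].[K+].[K+] | intermediate (not isolated)
15 | (2R)-6-[(3E)-5-(tert-butyldimethylsilyloxy)-4-methylpent-3-en-1-yl]-2-[2-(methoxy(methyl)amino)-2-oxoethyl]-2,3,4,7-tetrahydrooxepine-2-carboxylic acid | C/C(=C\CCC1=CCC[C@@](CC(=O)N(C)OC)(C(=O)O)OC1)CO[Si](C)(C)C(C)(C)C | intermediate
16 | 2-bromobenzene-1,4-diol | Oc1ccc(O)c(Br)c1 | starting material
17 | 2-bromo-1,4-bis(tert-butyldimethylsilyloxy)benzene | CC(C)(C)[Si](C)(C)Oc1ccc(O[Si](C)(C)C(C)(C)C)c(Br)c1 | intermediate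
18 | [2,5-bis(tert-butyldimethylsilyloxy)phenyl]magnesium bromide | CC(C)(C)[Si](C)(C)Oc1ccc(O[Si](C)(C)C(C)(C)C)c([Mg]Br)c1 | intermediate (not isolated)
19 | (2R)-2-{2-[2,5-bis(tert-butyldimethylsilyloxy)phenyl]-2-oxoethyl}-6-[(3E)-5-(tert-butyldimethylsilyloxy)-4-methylpent-3-en-1-yl]-2,3,4,7-tetrahydrooxepine-2-carboxylic acid | C/C(=C\CCC1=CCC[C@@](CC(=O)c2cc(O[Si](C)(C)C(C)(C)C)ccc2O[Si](C)(C)C(C)(C)C)(C(=O)O)OC1)CO[Si](C)(C)C(C)(C)C | intermediate
20 | (2R)-2-{2-[2,5-bis(tert-butyldimethylsilyloxy)phenyl]-2-oxoethyl}-6-[(3E)-5-hydroxy-4-methylpent-3-en-1-yl]-2,3,4,7-tetrahydrooxepine-2-carboxylic acid | C/C(=C\CCC1=CCC[C@@](CC(=O)c2cc(O[Si](C)(C)C(C)(C)C)ccc2O[Si](C)(C)C(C)(C)C)(C(=O)O)OC1)CO | intermediate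
21 | p-coumaric acid | OC(=O)/C=C/c1ccc(O)cc1 | starting material
22 | tert-butyldimethylsilyl (E)-3-[4-(tert-butyldimethylsilyloxy)phenyl]prop-2-enoate | CC(C)(C)[Si](C)(C)OC(=O)/C=C/c1ccc(O[Si](C)(C)C(C)(C)C)cc1 | intermediate (not isolated)
23 | (E)-3-[4-(tert-butyldimethylsilyloxy)phenyl]prop-2-enoic acid | OC(=O)/C=C/c1ccc(O[Si](C)(C)C(C)(C)C)cc1 | intermediate
24 | (E)-3-[4-(tert-butyldimethylsilyloxy)phenyl]prop-2-enoyl chloride | ClC(=O)/C=C/c1ccc(O[Si](C)(C)C(C)(C)C)cc1 | intermediate (not isolated)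
25 | tris-TBS ether of the target: (2R)-2-{2-[2,5-bis(tert-butyldimethylsilyloxy)phenyl]-2-oxoethyl}-6-[(3E)-5-{[(2E)-3-(4-(tert-butyldimethylsilyloxy)phenyl)prop-2-enoyl]oxy}-4-methylpent-3-en-1-yl]-2,3,4,7-tetrahydrooxepine-2-carboxylic acid | C/C(=C\CCC1=CCC[C@@](CC(=O)c2cc(O[Si](C)(C)C(C)(C)C)ccc2O[Si](C)(C)C(C)(C)C)(C(=O)O)OC1)COC(=O)/C=C/c1ccc(O[Si](C)(C)C(C)(C)C)cc1 | intermediate
26 | CNP0602535.1, (2R)-2-[2-(2,5-dihydroxyphenyl)-2-oxoethyl]-6-[(3E)-5-{[(2E)-3-(4-hydroxyphenyl)prop-2-enoyl]oxy}-4-methylpent-3-en-1-yl]-2,3,4,7-tetrahydrooxepine-2-carboxylic acid | C/C(=C\CCC1=CCC[C@@](CC(=O)c2cc(O)ccc2O)(C(=O)O)OC1)COC(=O)/C=C/c1ccc(O)cc1 | target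

Total step count: 14. Longest linear sequence: 9 steps (steps 4, 5, 6, 7, 8, 10, 11, 13, 14).

Steps most likely to fail

1. Step 8 (proposed new method). The radical may be reduced by the stannane before it adds to acrolein. The liberated tertiary alkoxide may add only slowly to the hindered vinylphosphonium salt. The seven-membered Wittig closure may lose out to intermolecular olefination or to isomerisation of the phosphonium salt. The fallback uses known chemistry, sets out from 5, 12 and 10, and comes back at 15. The Giese addition is run alone and aldehyde 13 is isolated. Wittig methylenation (Ph3P=CH2) should give 2-[(2R,4R)-4-(but-3-en-1-yl)-2-tert-butyl-5-oxo-1,3-dioxolan-4-yl]-N-methoxy-N-methylacetamide F1, and K2CO3/MeOH should open the acetal to methyl (2R)-2-hydroxy-2-[2-(methoxy(methyl)amino)-2-oxoethyl]hex-5-enoate F2. In parallel, triflate 10 is coupled with (tributylstannyl)methanol (Stille reaction) to (E)-6-(tert-butyldimethylsilyloxy)-5-methyl-2-methylidenehex-4-en-1-ol F3, which CBr4/PPh3 should convert into (E)-2-(bromomethyl)-6-(tert-butyldimethylsilyloxy)-5-methylhexa-1,4-diene F4. Williamson etherification of F2 with F4 (NaH, DMF) should give the diene ether F5, ring-closing metathesis (Grubbs II catalyst) the oxepine methyl ester F6, and LiOH the acid 15.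

2. Step 3. The tertiary bromide may lose HBr to the alkylidene dioxolanone, or hydrogen may be abstracted at the acetal carbon. The fallback replaces the radical route to the three-carbon arm by enolate chemistry; it sets out from 2 and comes back at 13. Allylation of the dianion of 2 (LiHMDS, allyl bromide, THF, −78 °C, attack trans to tert-butyl) should give (2R,4R)-4-allyl-2-tert-butyl-5-oxo-1,3-dioxolane-4-acetic acid F7. CDI and MeNH(OMe)·HCl should give its Weinreb amide F8. Hydroboration and oxidation (9-BBN, then NaBO3) should give the primary alcohol F9, and Dess–Martin oxidation the aldehyde 13, which then enters step 8 at the silanolate stage.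

3. Step 10. The hindered ortho-silyloxy aryl Grignard reagent may add slowly, deprotonate next to the amide, or undergo silyl migration. The fallback builds the ketone through the alcohol oxidation level; it sets out from 15 and comes back at 19. Reduction of the Weinreb amide with Cp2Zr(H)Cl should give the aldehyde acid F10. Addition of 18 should give the benzylic carbinol F11 (both epimers at the new carbinol centre), and Dess–Martin oxidation the ketone 19.

Further compounds
F1 | step 8 | 2-[(2R,4R)-4-(but-3-en-1-yl)-2-tert-butyl-5-oxo-1,3-dioxolan-4-yl]-N-methoxy-N-methylacetamide | CON(C)C(=O)C[C@@]1(CCC=C)O[C@@H](C(C)(C)C)OC1=O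
F2 | step 8 | methyl (2R)-2-hydroxy-2-[2-(methoxy(methyl)amino)-2-oxoethyl]hex-5-enoate | CON(C)C(=O)C[C@@](CCC=C)(O)C(=O)OC
F3 | step 8 | (E)-6-(tert-butyldimethylsilyloxy)-5-methyl-2-methylidenehex-4-en-1-ol | C/C(=C\CCC(=C)CO)CO[Si](C)(C)C(C)(C)C
F4 | step 8 | (E)-2-(bromomethyl)-6-(tert-butyldimethylsilyloxy)-5-methylhexa-1,4-diene | C/C(=C\CCC(=C)CBr)CO[Si](C)(C)C(C)(C)C
F5 | step 8 | methyl (2R)-2-{[(E)-6-(tert-butyldimethylsilyloxy)-5-methyl-2-methylidenehex-4-en-1-yl]oxy}-2-[2-(methoxy(methyl)amino)-2-oxoethyl]hex-5-enoate | C/C(=C\CCC(=C)CO[C@](CCC=C)(CC(=O)N(C)OC)C(=O)OC)CO[Si](C)(C)C(C)(C)C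
F6 | step 8 | methyl (2R)-6-[(3E)-5-(tert-butyldimethylsilyloxy)-4-methylpent-3-en-1-yl]-2-[2-(methoxy(methyl)amino)-2-oxoethyl]-2,3,4,7-tetrahydrooxepine-2-carboxylate | C/C(=C\CCC1=CCC[C@@](CC(=O)N(C)OC)(C(=O)OC)OC1)CO[Si](C)(C)C(C)(C)C
F7 | step 3 | (2R,4R)-4-allyl-2-tert-butyl-5-oxo-1,3-dioxolane-4-acetic acid | OC(=O)C[C@@]1(CC=C)O[C@@H](C(C)(C)C)OC1=O
F8 | step 3 | 2-[(2R,4R)-4-allyl-2-tert-butyl-5-oxo-1,3-dioxolan-4-yl]-N-methoxy-N-methylacetamide | CON(C)C(=O)C[C@@]1(CC=C)O[C@@H](C(C)(C)C)OC1=O
F9 | step 3 | 2-[(2R,4R)-2-tert-butyl-4-(3-hydroxypropyl)-5-oxo-1,3-dioxolan-4-yl]-N-methoxy-N-methylacetamide | CON(C)C(=O)C[C@@]1(CCCO)O[C@@H](C(C)(C)C)OC1=O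
F10 | step 10 | (2R)-6-[(3E)-5-(tert-butyldimethylsilyloxy)-4-methylpent-3-en-1-yl]-2-(2-oxoethyl)-2,3,4,7-tetrahydrooxepine-2-carboxylic acid | C/C(=C\CCC1=CCC[C@@](CC=O)(C(=O)O)OC1)CO[Si](C)(C)C(C)(C)C
F11 | step 10 | (2R)-2-{2-[2,5-bis(tert-butyldimethylsilyloxy)phenyl]-2-hydroxyethyl}-6-[(3E)-5-(tert-butyldimethylsilyloxy)-4-methylpent-3-en-1-yl]-2,3,4,7-tetrahydrooxepine-2-carboxylic acid | C/C(=C\CCC1=CCC[C@@](CC(O)c2cc(O[Si](C)(C)C(C)(C)C)ccc2O[Si](C)(C)C(C)(C)C)(C(=O)O)OC1)CO[Si](C)(C)C(C)(C)C
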